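## Retrosynthetic overview
1. Target 15 ⇒ diol 13 (the two alcohols are told apart by sterics on acylation) ⇒ diketo acrylate 12 (one hydride reagent, both C=O attacked anti to the axial C10 methyl).
2. 12 ⇒ cut C7–C11: enamine of bicyclic dione 8 plus methyl 3-nitroacrylate 9 (Michael addition, then loss of HNO2).
3. 8 ⇒ cut C4=C5: aldol condensation closes ring A from 1,5-diketone 6, which is stored as dihydropyran 5.
4. 5 ⇒ cut C1–C10 and O–C5: enantioselective Brønsted acid catalysed inverse-demand oxa-Diels–Alder of achiral enol ether 3 with ethyl vinyl ketone 4. This sets C10, which controls every later centre.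
5. 3 ⇒ ring B is taken whole from 2,5-dimethoxytoluene 1 (Birch reduction, site-selective ketalisation). Ring order: B from the arene, then A.

Assumption: methyl (E)-3-nitroacrylate 9 is taken as a catalogue compound. Positions are given in eudesmane numbering (C10 quaternary carbon, C4=C5 ring alkene, C3 isobutyrate carbon, C7 acrylate-bearing carbon, C8 acetate carbon). The target is 3S,7R,8R,10R, that is 3β-O, 7β-C, 8β-O, 10β-Me.

## Route

Step 1
Reactants: 1 2,5-dimethoxytoluene
Product: 2 1,4-dimethoxy-2-methylcyclohexa-1,4-diene
Conditions: Li (2.5 equiv), t-BuOH (2.5 equiv), NH3(l)/THF, −78 to −33 °C; MeOH quench, basic work-up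
Reagents that add atoms: none
Why: Birch reduction leaves the two methoxy-bearing carbons and the methyl-bearing carbon sp2, so the product is the achiral bis(enol ether) of 2-methylcyclohexane-1,4-dione and no stereocentre is formed.

Step 2
Reactants: 2 1,4-dimethoxy-2-methylcyclohexa-1,4-diene
Product: 3 8-methoxy-7-methyl-1,4-dioxaspiro[4.5]dec-7-ene
Conditions: HOCH2CH2OH (1.0 equiv), PPTS (1 mol %), 4 Å MS, CH2Cl2, −20 to 0 °C; Et3N quench
Reagents that add atoms: ethylene glycol, OCCO
Why: Acid-catalysed enol ether to ketal exchange is rate-limited by C-protonation, which is roughly ten times faster at the trisubstituted C7=C8 enol ether than at the tetrasubstituted C5=C10 one, and the product keeps the more stable alkene, so kinetics and thermodynamics both give achiral 3.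

Step 3
Reactants: 3 8-methoxy-7-methyl-1,4-dioxaspiro[4.5]dec-7-ene, 4 ethyl vinyl ketone (pent-1-en-3-one)
Product: 5 (4aR,8aS)-2-ethyl-8a-methoxy-4a-methyl-4,4a,5,7,8,8a-hexahydrospiro[chromene-6,2'-[1,3]dioxolane] (cis-fused; methyl and methoxy on the same face)
Conditions: BINOL-derived confined imidodiphosphorimidate (IDPi) Brønsted acid (3 mol %, antipode chosen to give 4aR), 4 (1.5 equiv), 4 Å MS, toluene, −40 °C, 48 h; Et3N quench
Reagents that add atoms: none
Why: Proposed new method: a catalytic enantioselective inverse-electron-demand oxa-Diels–Alder of a simple vinyl ketone with a fully substituted alkyl enol ether, in which the confined acid protonates s-cis 4, the enol ether carbon C10 attacks the free CH2 terminus first (highly asynchronous), and the methyl oxocarbenium/enol pair held by the chiral anion then closes O–C5 on the same face, which returns the proton without any external nucleophile, so the pocket's choice between the two faces of flat, achiral 3 sets the quaternary C10 (and a transient C5), the closest known reaction types being thermal or Lewis acid oxa-Diels–Alder of vinyl ketones with enol ethers, chiral phosphoric acid enol-catalysis Michael additions of α-branched ketones to vinyl ketones, and IDPi Mukaiyama–Michael reactions.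

Step 4
Reactants: 5 (4aR,8aS)-2-ethyl-8a-methoxy-4a-methyl-4,4a,5,7,8,8a-hexahydrospiro[chromene-6,2'-[1,3]dioxolane]
Product: 8 (4aR)-1,4a-dimethyl-4,4a,7,8-tetrahydronaphthalene-2,6(3H,5H)-dione (10R; 3-enone plus 8-ketone), via diketone ketal 6 (not isolated), via enone ketal 7 (not isolated)
Conditions: 0.1 M HCl, THF/H2O, 0 °C, 30 min; then KOH, MeOH, 50 °C; then 3 M HCl to pH 1, rt (one flask)
Reagents that add atoms: water, O
Why: The cyclic enol ether/mixed ketal hydrolyses far faster than the dioxolane, the freed 1,5-diketone undergoes the intramolecular aldol condensation of a Robinson annulation while C8 is still masked (so only the six-membered enone can form), and final acetal hydrolysis frees the C8 ketone, with C5 becoming sp2 and the quaternary C10 unable to epimerise.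

Step 5
Reactants: 8 (4aR)-1,4a-dimethyl-4,4a,7,8-tetrahydronaphthalene-2,6(3H,5H)-dione, 9 methyl (E)-3-nitroacrylate
Product: 12 methyl (7R,10R)-3,8-dioxoeudesma-4,11(13)-dien-12-oate, via pyrrolidine enamine 10 (not isolated), via nitro ester 11 (not isolated)
Conditions: pyrrolidine (1.1 equiv), 4 Å MS, benzene, rt, evaporate; 9 (1.0 equiv), THF, −40 to 0 °C; aq AcOH/NaOAc, rt, extract; Et3N (1.5 equiv), CH2Cl2, rt
Reagents that add atoms: water, O
Why: This is a Stork enamine Michael addition to a β-nitroacrylate followed by E1cB loss of nitrite (the nitroacrylate acts as an α-acrylate cation equivalent), in which the unhindered saturated ketone forms its enamine in preference to the 4-methyl enone and away from neopentyl C9, nitro directs bond formation to the ester-bearing carbon, and Et3N equilibrates the acidic C7–H so that the acrylate sits equatorial (7β, cis to the 10-methyl; about 5:1 expected, minor epimer separated and re-equilibrated).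

Step 6
Reactants: 12 methyl (7R,10R)-3,8-dioxoeudesma-4,11(13)-dien-12-oate
Product: 13 methyl (3S,7R,8R,10R)-3,8-dihydroxyeudesma-4,11(13)-dien-12-oate (3β-OH, 8β-OH)
Conditions: LiAlH(Ot-Bu)3 (3 equiv), THF, −78 to −10 °C; cold pH 7 buffer/Rochelle salt
Reagents that add atoms: none
Why: In this substrate-controlled diastereoselective hydride reduction the axial 10β-methyl shields the β face of both carbonyls, so the bulky reagent attacks from the α face to give the pseudo-equatorial 3β allylic alcohol and the axial 8β alcohol, does not touch the ester or acrylate, and leaves behind any residual 7α epimer, whose C8 carbonyl is blocked on both faces.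

Step 7
Reactants: 13 methyl (3S,7R,8R,10R)-3,8-dihydroxyeudesma-4,11(13)-dien-12-oate
Product: 15 methyl (3S,7R,8R,10R)-8-acetoxy-3-(isobutyryloxy)eudesma-4,11(13)-dien-12-oate (CNP0127901.1), via 3-O-isobutyrate 14 (not isolated)
Conditions: i-PrCOCl (1.05 equiv), pyridine, CH2Cl2, −30 °C; then Ac2O (5 equiv), DMAP (0.2 equiv), 0 °C to rt
Reagents that add atoms: isobutyryl chloride, CC(C)C(=O)Cl; acetic anhydride, CC(=O)OC(C)=O
Why: Sterically differentiated esterification acylates the equatorial allylic 3β-OH long before the axial 8β-OH (flanked by C7 and syn-axial to the methyl), and DMAP-catalysed acetylation then caps O8 faster than the neutral alcohol can lactonise, with no stereocentre touched.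

## Compound list
1 | 2,5-dimethoxytoluene | COc1ccc(OC)c(C)c1 | starting material
2 | 1,4-dimethoxy-2-methylcyclohexa-1,4-diene | COC1=CCC(OC)=C(C)C1 | intermediate
3 | 8-methoxy-7-methyl-1,4-dioxaspiro[4.5]dec-7-ene | COC1=C(C)CC2(CC1)OCCO2 | intermediate
4 | ethyl vinyl ketone | C=CC(=O)CC | starting material
5 | (4aR,8aS)-2-ethyl-8a-methoxy-4a-methyl-4,4a,5,7,8,8a-hexahydrospiro[chromene-6,2'-[1,3]dioxolane] | CCC1=CC[C@]2(C)CC3(CC[C@]2(OC)O1)OCCO3 | intermediate
6 | (R)-7-methyl-7-(3-oxopentyl)-1,4-dioxaspiro[4.5]decan-8-one | CCC(=O)CC[C@]1(C)CC2(CCC1=O)OCCO2 | intermediate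
7 | (8a'R)-5',8a'-dimethyl-3',4',8',8a'-tetrahydro-1'H-spiro[[1,3]dioxolane-2,2'-naphthalen]-6'(7'H)-one | CC1=C2CCC3(C[C@@]2(C)CCC1=O)OCCO3 | intermediate
8 | (4aR)-1,4a-dimethyl-4,4a,7,8-tetrahydronaphthalene-2,6(3H,5H)-dione | CC1=C2CCC(=O)C[C@@]2(C)CCC1=O | intermediate
9 | methyl (E)-3-nitroacrylate | COC(=O)/C=C/[N+](=O)[O-] | starting material
10 | (4aR)-1,4a-dimethyl-6-(pyrrolidin-1-yl)-4,4a,5,8-tetrahydronaphthalen-2(3H)-one (Δ7 enamine) | CC1=C2CC=C(N3CCCC3)C[C@@]2(C)CCC1=O | intermediate
11 | methyl (10R)-13-nitro-3,8-dioxoeudesm-4-en-12-oate (mixture of C7/C11 epimers) | COC(=O)C(C[N+](=O)[O-])C1CC2=C(C)C(=O)CC[C@]2(C)CC1=O | intermediate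
12 | methyl (7R,10R)-3,8-dioxoeudesma-4,11(13)-dien-12-oate | C=C(C(=O)OC)[C@H]1CC2=C(C)C(=O)CC[C@]2(C)CC1=O | intermediate
13 | methyl (3S,7R,8R,10R)-3,8-dihydroxyeudesma-4,11(13)-dien-12-oate | C=C(C(=O)OC)[C@H]1CC2=C(C)[C@@H](O)CC[C@]2(C)C[C@H]1O | intermediate
14 | methyl (3S,7R,8R,10R)-8-hydroxy-3-(isobutyryloxy)eudesma-4,11(13)-dien-12-oate | C=C(C(=O)OC)[C@H]1CC2=C(C)[C@@H](OC(=O)C(C)C)CC[C@]2(C)C[C@H]1O | intermediate
15 | methyl (3S,7R,8R,10R)-8-acetoxy-3-(isobutyryloxy)eudesma-4,11(13)-dien-12-oate | C=C(C(=O)OC)[C@H]1CC2=C(C)[C@@H](OC(=O)C(C)C)CC[C@]2(C)C[C@H]1OC(C)=O | target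

## Step count and risks
Total step count: 7. Longest linear sequence: 7 (1 → 15; 4 and 9 are bought).

**Step 3 (new reaction).**
- Likely failures are low ee, acid-induced migration of the enol ether double bond to C5=C6, or oligomerisation of 4.
- An open, ene-type Michael adduct instead of the closed pyran would do no harm, because it gives the same 6 in step 4.
- The fallback uses known chemistry. It sets out from 3 and comes back at 6.
- Compound 3 is hydrolysed with aqueous oxalic acid in THF to racemic 7-methyl-1,4-dioxaspiro[4.5]decan-8-one F1, whose labile α-centre is erased on enolisation.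
- This ketone is then added to 4 under established chiral phosphoric acid enol catalysis (TRIP-type acid, 5–10 mol %, toluene, 40 °C). This is a stereoconvergent Michael addition of an α-branched cyclic ketone to a vinyl ketone.
- The product is 6, which enters step 4 at the KOH stage.

**Step 5.**
- Likely failures are competing dienamine formation at the enone, double addition, base-induced drift of the acrylate alkene to the C7=C11 position, or a poor C7 epimer ratio.
- The fallback reverses the polarity at C11. It sets out from 8 and comes back at 11.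
- Dione 8 is condensed at C7 with methyl glyoxylate (cat. TsOH, toluene, water removal) to methyl (E)-3,8-dioxo-13-noreudesma-4,7(11)-dien-12-oate F2.
- Nitromethane with catalytic DBU then adds to C11, the position β to the ketone of this γ-oxo enoate. This gives nitro ester 11, which continues with the Et3N stage of step 5.

**Step 6.**
- Likely failures are closure of the 8β-alkoxide onto the ester, or stereoisomers that are hard to separate at the diol stage.
- The fallback goes through the lactone on purpose. It sets out from 12 and comes back at 13.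
- After the same hydride reduction the crude product is fully lactonised (cat. TsOH, CH2Cl2) to 3β-hydroxyeudesma-4,11(13)-dien-12,8β-olide F3, where diastereomers are removed by chromatography or crystallisation.
- LiOH (1.05 equiv, THF/H2O, 0 °C) opens F3 to lithium 3β,8β-dihydroxyeudesma-4,11(13)-dien-12-oate F4.
- The dried salt is alkylated on the carboxylate with MeI in DMF, conditions that are neither acidic nor strongly basic. This gives 13, which is taken directly into step 7.

## Further compounds
F1 | step 3 | rac-7-methyl-1,4-dioxaspiro[4.5]decan-8-one | CC1CC2(CCC1=O)OCCO2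
F2 | step 5 | methyl (E)-3,8-dioxo-13-noreudesma-4,7(11)-dien-12-oate (10R) | COC(=O)/C=C1\CC2=C(C)C(=O)CC[C@]2(C)CC1=O
F3 | step 6 | 3β-hydroxyeudesma-4,11(13)-dien-12,8β-olide (3S,7R,8R,10R) | C=C1C(=O)O[C@@H]2C[C@@]3(C)CC[C@H](O)C(C)=C3C[C@H]12
F4 | step 6 | lithium 3β,8β-dihydroxyeudesma-4,11(13)-dien-12-oate | [Li+].C=C(C(=O)[O-])[C@H]1CC2=C(C)[C@@H](O)CC[C@]2(C)C[C@H]1O
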